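**Plan**

- Retrosynthesis: the 5-O-benzyl and 2'-O-methyl bonds are cut first. Ring B is then cut at C1'–C2' and C5'–C6' into cyclobutenone and a methoxyalkyne already bonded to C2. The C2–alkyne bond is cut next, leaving a 5-benzyloxychromone, whose pyranone goes back to an o-hydroxyacetophenone and 3,4,5-trimethoxyphenol.
- Enabling feature: in ring B the two carbons flanking C1' (C2' and C6') both carry oxygen while C3'–C5' are CH. This is the resorcinol pattern that a vinylketene and an ynol ether assemble, so the crowded C2–C1' bond can be laid down early as an unhindered C2–C(sp) bond.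
- Forward order: ring A is bought, ring C is closed on it as a chromone, C2 is alkynylated, and ring B is grown last by benzannulation; O-methylation and debenzylation finish the route.
- Stereochemistry: the only stereocentre, C2 (S), is set by the CuI/chiral bisoxazoline-controlled addition of a copper acetylide to the 4-silyloxybenzopyrylium ion. Every later step avoids strong acid and base so that ring C cannot open and reclose.

Key step: step 10

Assumption: one enantiomer of the ligand in step 7 is taken to give the 2S adduct by analogy with arylacetylenes; a calibration run settles which.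

**Step 1**
Reactants: 1 3,4,5-trimethoxyphenol
Product: 2 1,2,3,5-tetramethoxybenzene
Conditions: MeI, K2CO3, acetone, reflux
Reagents that add atoms: iodomethane, CI
Why: Williamson etherification of the phenoxide, which makes all four oxygens equal so that the next step can choose which one is freed.

**Step 2**
Reactants: 2 1,2,3,5-tetramethoxybenzene
Product: 3 1-(2-hydroxy-3,4,6-trimethoxyphenyl)ethan-1-one
Conditions: AcCl (1.1 equiv), AlCl3 (2.2 equiv), CH2Cl2, 0 °C to rt; aq. HCl work-up
Reagents that add atoms: acetyl chloride, CC(Cl)=O
Why: Friedel–Crafts acylation at one of the two equivalent free positions, after which AlCl3 chelated to the new ketone should cleave the ortho methyl ether that is also flanked by a methoxy group (the more crowded, more basic one), placing the free phenol next to the 3,4-dimethoxy pair as ring C requires.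

**Step 3**
Reactants: 3 1-(2-hydroxy-3,4,6-trimethoxyphenyl)ethan-1-one; 4 N,N-dimethylformamide dimethyl acetal
Product: 6 5,7,8-trimethoxy-4H-chromen-4-one, via enaminone 5 (not isolated)
Conditions: 4 (2 equiv), toluene, 100 °C; evaporate; conc. HCl, CH2Cl2, 40 °C
Reagents that add atoms: none
Why: Condensation of the methyl ketone with the amide acetal gives the enaminone, and acid then promotes conjugate addition of the phenol and loss of dimethylamine (enaminone route to chromones).

**Step 4**
Reactants: 6 5,7,8-trimethoxy-4H-chromen-4-one
Product: 7 5-hydroxy-7,8-dimethoxy-4H-chromen-4-one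
Conditions: BCl3 (1.5 equiv), CH2Cl2, −78 to 0 °C; aq. NaHCO3
Reagents that add atoms: none
Why: Chelation-controlled demethylation, in which BCl3 bridges the C4 carbonyl and the peri 5-methoxy oxygen and chloride removes only that methyl group, the 7- and 8-ethers having no such assistance.

**Step 5**
Reactants: 7 5-hydroxy-7,8-dimethoxy-4H-chromen-4-one
Product: 8 5-(benzyloxy)-7,8-dimethoxy-4H-chromen-4-one
Conditions: BnBr, K2CO3, n-Bu4NI (cat.), DMF, 60 °C
Reagents that add atoms: benzyl bromide, BrCc1ccccc1
Why: Williamson benzylation of the chelated phenol, which needs DMF and gentle heating but no strong base, so the base-sensitive pyranone should stay closed.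

**Step 6**
Reactants: 9 chloroacetaldehyde dimethyl acetal
Product: 11 methoxyacetylene, via sodium methoxyacetylide 10 (not isolated)
Conditions: NaNH2 (3 equiv), liq. NH3, −33 °C; NH3 evaporated; sat. aq. NaCl, −20 °C; 11 distilled into toluene at −78 °C
Reagents that add atoms: none
Why: Successive base-induced eliminations of HCl and methanol from the chloro acetal give the sodium alkoxyacetylide, and protonation frees the volatile ynol ether (classical alkoxyacetylene preparation).

**Step 7**
Reactants: 8 5-(benzyloxy)-7,8-dimethoxy-4H-chromen-4-one; 11 methoxyacetylene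
Product: 14 (2S)-5-(benzyloxy)-7,8-dimethoxy-2-(methoxyethynyl)chroman-4-one, via silyloxybenzopyrylium triflate 12 (not isolated), via silyl enol ether 13 (not isolated)
Conditions: TBSOTf (1.05 equiv), CH2Cl2, rt; then CuI (10 mol %), 2,2'-(propane-2,2-diyl)bis(4-phenyl-4,5-dihydrooxazole) (12 mol %, the enantiomer that gives the 2S adduct), iPr2NEt (1.3 equiv), 11 (1.5 equiv), toluene, −78 °C; then TBAF, AcOH, THF, −78 °C
Reagents that add atoms: none
Why: Proposed new method: TBSOTf turns the chromone into benzopyrylium triflate 12, CuI and the amine convert the terminal ynol ether into a copper acetylide held by the C2-symmetric bisoxazoline, and this acetylide should add to C2 of the cation from the face left open by the ligand phenyl groups to set C2 as S, after which buffered fluoride unmasks the ketone from enol ether 13 without acid (which would hydrate the ynol ether) or a free enolate (which would open ring C); the closest known reaction is the CuI–bisoxazoline enantioselective alkynylation of 4-silyloxybenzopyrylium triflates with aryl- and alkylacetylenes, and the extension rests on the known ability of alkoxyacetylenes to form copper acetylides in Sonogashira-type couplings.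

**Step 8**
Reactants: 15 3-oxocyclobutane-1-carboxylic acid
Product: 16 3-bromocyclobutan-1-one
Conditions: HgO, Br2, MgSO4, CH2Cl2, reflux
Reagents that add atoms: bromine, BrBr
Why: Hunsdiecker bromodecarboxylation in the Cristol–Firth variant (acyl hypobromite formed on HgO, radical loss of CO2), which tolerates the ketone.

**Step 9**
Reactants: 16 3-bromocyclobutan-1-one
Product: 17 cyclobut-2-en-1-one
Conditions: n-Bu3N, neat, rt, reduced pressure, 17 collected at −78 °C
Reagents that add atoms: none
Why: β-Elimination of HBr from the β-bromo ketone (E1cB) by a high-boiling, non-nucleophilic amine, with the volatile enone removed as it forms so that it cannot polymerise.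

**Step 10**
Reactants: 14 (2S)-5-(benzyloxy)-7,8-dimethoxy-2-(methoxyethynyl)chroman-4-one; 17 cyclobut-2-en-1-one
Product: 22 (2S)-5-(benzyloxy)-2-(2-hydroxy-6-methoxyphenyl)-7,8-dimethoxychroman-4-one, via vinylketene 18 (not isolated), via vinylcyclobutenone 19 (not isolated), via dienylketene 20 (not isolated), via cyclohexadienone 21 (not isolated)
Conditions: 17 (2 equiv, two portions), toluene, sealed tube, 80 °C then 110 °C
Reagents that add atoms: none
Why: Heat opens cyclobutenone by 4π electrocyclic ring opening to vinylketene 18, whose ketene C=C adds [2+2] to the ynol ether so that the nucleophilic alkyne carbon bearing C2 bonds to the ketene carbonyl carbon (C1'–C2') and the methoxy-bearing carbon bonds to the ketene α-carbon (C5'–C6'), giving vinylcyclobutenone 19. A second 4π opening gives dienylketene 20, which closes ring B by 6π electrocyclisation (C2'–C3') to cyclohexadienone 21, and tautomerisation should deliver the phenol with OH and OMe on the two carbons flanking C1'. The closest known reaction is the Danheiser benzannulation of cyclobutenones with 1-alkoxyalkynes to 3-alkoxyphenols. No stereocentre is created; C2 is a spectator that should be kept because the cascade is thermal, free of acid and base, and the methyl ynol ether has no β-hydrogen for retro-ene loss of a ketene. The step needs regioselectivity in the [2+2] addition, secured by the polarisation of the MeO–C≡C unit, and chemoselectivity for the alkyne over the C4 ketone and the arenes, which are not ketenophiles at this temperature.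

**Step 11**
Reactants: 22 (2S)-5-(benzyloxy)-2-(2-hydroxy-6-methoxyphenyl)-7,8-dimethoxychroman-4-one
Product: 23 (2S)-5-(benzyloxy)-2-(2,6-dimethoxyphenyl)-7,8-dimethoxychroman-4-one
Conditions: Me3SiCHN2 (hexanes, 3 equiv), iPr2NEt (1.5 equiv), MeCN–MeOH, 0 °C to rt
Reagents that add atoms: (trimethylsilyl)diazomethane, C[Si](C)(C)C=[N+]=[N-]
Why: O-Methylation of the phenol by a diazomethane surrogate (proton transfer to the diazo carbon, then methylation of the phenoxide), mild enough that the ketone, the benzyl ether and the C2 centre should be untouched.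

**Step 12**
Reactants: 23 (2S)-5-(benzyloxy)-2-(2,6-dimethoxyphenyl)-7,8-dimethoxychroman-4-one
Product: 24 (2S)-5-hydroxy-7,8,2',6'-tetramethoxyflavanone
Conditions: H2 (1 atm), 10% Pd/C, EtOAc, rt
Reagents that add atoms: none
Why: Catalytic hydrogenolysis of the aryl benzyl ether under neutral conditions, expected to be faster than cleavage of the cyclic benzylic C2–O1 bond shielded by the 2,6-dimethoxyphenyl group, so the chelated 5-OH is freed with C2 intact.

**Compound list**

1 | 3,4,5-trimethoxyphenol | COc1cc(O)cc(OC)c1OC | starting material
2 | 1,2,3,5-tetramethoxybenzene | COc1cc(OC)c(OC)c(OC)c1 | intermediate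
3 | 1-(2-hydroxy-3,4,6-trimethoxyphenyl)ethan-1-one | CC(=O)c1c(O)c(OC)c(OC)cc1OC | intermediate
4 | N,N-dimethylformamide dimethyl acetal | COC(OC)N(C)C | starting material
5 | (E)-3-(dimethylamino)-1-(2-hydroxy-3,4,6-trimethoxyphenyl)prop-2-en-1-one | CN(C)/C=C/C(=O)c1c(O)c(OC)c(OC)cc1OC | intermediate
6 | 5,7,8-trimethoxy-4H-chromen-4-one | COc1cc(OC)c2c(c1OC)occc2=O | intermediate
7 | 5-hydroxy-7,8-dimethoxy-4H-chromen-4-one | COc1cc(O)c2c(c1OC)occc2=O | intermediate
8 | 5-(benzyloxy)-7,8-dimethoxy-4H-chromen-4-one | COc1cc(OCc3ccccc3)c2c(c1OC)occc2=O | intermediate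
9 | chloroacetaldehyde dimethyl acetal (2-chloro-1,1-dimethoxyethane) | COC(CCl)OC | starting material
10 | sodium methoxyacetylide | [Na+].[C-]#COC | intermediate
11 | methoxyacetylene (methoxyethyne) | COC#C | intermediate
12 | 5-(benzyloxy)-4-[(tert-butyldimethylsilyl)oxy]-7,8-dimethoxychromenylium triflate | COc1cc(OCc3ccccc3)c2c(O[Si](C)(C)C(C)(C)C)cc[o+]c2c1OC.[O-]S(=O)(=O)C(F)(F)F | intermediate
13 | (2S)-5-(benzyloxy)-4-[(tert-butyldimethylsilyl)oxy]-7,8-dimethoxy-2-(methoxyethynyl)-2H-chromene | COC#C[C@@H]1C=C(O[Si](C)(C)C(C)(C)C)c2c(OCc3ccccc3)cc(OC)c(OC)c2O1 | intermediate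
14 | (2S)-5-(benzyloxy)-7,8-dimethoxy-2-(methoxyethynyl)chroman-4-one | COC#C[C@@H]1CC(=O)c2c(OCc3ccccc3)cc(OC)c(OC)c2O1 | intermediate
15 | 3-oxocyclobutane-1-carboxylic acid | O=C1CC(C(=O)O)C1 | starting material
16 | 3-bromocyclobutan-1-one | O=C1CC(Br)C1 | intermediate
17 | cyclobut-2-en-1-one | O=C1C=CC1 | intermediate
18 | vinylketene (buta-1,3-dien-1-one) | C=CC=C=O | intermediate
19 | (2S)-5-(benzyloxy)-7,8-dimethoxy-2-(2-methoxy-4-oxo-3-vinylcyclobut-1-en-1-yl)chroman-4-one (both epimers at the vinyl-bearing carbon) | C=CC1C(=O)C(=C1OC)[C@@H]2CC(=O)c3c(OCc4ccccc4)cc(OC)c(OC)c3O2 | intermediate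
20 | (2S)-5-(benzyloxy)-7,8-dimethoxy-2-[(3E)-3-methoxy-1-oxohexa-1,3,5-trien-2-yl]chroman-4-one | O=C=C(/C(OC)=C\C=C)[C@@H]1CC(=O)c2c(OCc3ccccc3)cc(OC)c(OC)c2O1 | intermediate
21 | (2S)-5-(benzyloxy)-7,8-dimethoxy-2-(2-methoxy-6-oxocyclohexa-1,3-dien-1-yl)chroman-4-one | O=C1CC=CC(OC)=C1[C@@H]2CC(=O)c3c(OCc4ccccc4)cc(OC)c(OC)c3O2 | intermediate
22 | (2S)-5-(benzyloxy)-2-(2-hydroxy-6-methoxyphenyl)-7,8-dimethoxychroman-4-one | COc1cc(OCc3ccccc3)c2c(c1OC)O[C@H](c1c(O)cccc1OC)CC2=O | intermediate
23 | (2S)-5-(benzyloxy)-2-(2,6-dimethoxyphenyl)-7,8-dimethoxychroman-4-one | COc1cc(OCc3ccccc3)c2c(c1OC)O[C@H](c1c(OC)cccc1OC)CC2=O | intermediate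
24 | (2S)-5-hydroxy-7,8,2',6'-tetramethoxyflavanone [(2S)-2-(2,6-dimethoxyphenyl)-5-hydroxy-7,8-dimethoxychroman-4-one] | COc1cc(O)c2c(c1OC)O[C@H](c1c(OC)cccc1OC)CC2=O | target

**Step count and risks**

Total: 12 steps. Longest linear sequence: 9 steps (1, 2, 3, 4, 5, 7, 10, 11, 12); steps 6 and 8–9 make the two small partners.

Steps most likely to fail:

1. Step 7 (proposed new method). The neutral ynol ether is nucleophilic at its unsubstituted carbon and may attack the benzopyrylium ion without copper, or be consumed by silyl triflate; either would cause poor facial selectivity or loss of the alkyne. The fallback, built from known reaction types, sets out from 8 (as its triflate 12) and 11 and comes back at 14. Alkyne 11 is deprotonated with n-BuLi in THF at −78 °C to lithium methoxyacetylide F1, which is transmetalated with ZnBr2 to bromo(methoxyethynyl)zinc F2. Silyl-triflate-promoted conjugate addition of this alkynylzinc halide to 12 should give the racemic silyl enol ether F3, and the same buffered fluoride work-up the racemic chromanone F4. Preparative chromatography on a chiral stationary phase (cellulose tris(3,5-dimethylphenylcarbamate)) then supplies 14, with the (2R) enantiomer F5 set aside.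

2. Step 10. Cyclobutenone may polymerise before it opens, and excess vinylketene may acylate the phenol as it forms. The fallback sets out from 14 and comes back at 22. Vinylketene 18 is generated at 0 °C by 1,4-dehydrochlorination of (E)-but-2-enoyl chloride with Et3N in CH2Cl2 in the presence of 14, so the [2+2] addition to 19 should occur without heating. The ammonium salt is filtered off, the solvent is exchanged for toluene, and heating at 80 °C carries 19 through 20 and 21 to 22. This detour makes no compound outside the list (F0).

3. Step 11. The phenol is hindered by the adjacent chromanone, and slow methylation would let amine-promoted opening of ring C (retro-oxa-Michael) compete and erode C2. The fallback sets out from 22 and comes back at 23: Mitsunobu etherification with methanol (PPh3, DIAD, THF, 0 °C), in which the phenol is alkylated by a methoxyphosphonium ion and neither a diazo compound nor an amine base is present. It makes no compound outside the list (F0).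

**Further compounds**

F1 | step 7 | lithium methoxyacetylide | [Li+].[C-]#COC
F2 | step 7 | bromo(methoxyethynyl)zinc | COC#C[Zn]Br
F3 | step 7 | racemic 5-(benzyloxy)-4-[(tert-butyldimethylsilyl)oxy]-7,8-dimethoxy-2-(methoxyethynyl)-2H-chromene | COC#CC1C=C(O[Si](C)(C)C(C)(C)C)c2c(OCc3ccccc3)cc(OC)c(OC)c2O1
F4 | step 7 | racemic 5-(benzyloxy)-7,8-dimethoxy-2-(methoxyethynyl)chroman-4-one | COC#CC1CC(=O)c2c(OCc3ccccc3)cc(OC)c(OC)c2O1
F5 | step 7 | (2R)-5-(benzyloxy)-7,8-dimethoxy-2-(methoxyethynyl)chroman-4-one | COC#C[C@H]1CC(=O)c2c(OCc3ccccc3)cc(OC)c(OC)c2O1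
F0 | step 10 | none | none
F0 | step 11 | none | none
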